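**Assumption:** Perlatolic acid has no stereocentres and no stereogenic double bonds, so it is achiral; "single enantiomer" is moot and no stereocontrol step is needed.

## Retrosynthetic overview

1. Target 13 ⇐ benzyl ester 12 (hydrogenolysis) ⇐ depside triol 10 (regioselective 4-O-methylation of the one non-chelated phenol).
2. Key step: the depside C–O bond and the whole A ring are disconnected together. 10 ⇐ phenol 9 + the acylketene released from diketo-dioxinone 7 (ketene trapping, then aldol aromatisation). No preformed A-ring acid is esterified.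
3. The B ring (benzyl olivetolate 9) comes from the same diketo-dioxinone 7 with BnOH by the same cascade.
4. 7 ⇐ dioxinone 4 + acetyl chloride + hexanoyl Weinreb amide 3 (vinylogous acylation, then dianion Claisen).
5. Ring order: B ring first (step 4), A ring last (step 5).

## Route

**Step 1**
Reactants: 1 hexanoyl chloride; 2 N,O-dimethylhydroxylamine hydrochloride
Product: 3 N-methoxy-N-methylhexanamide
Conditions: pyridine (2.2 equiv), CH2Cl2, 0 °C → rt
Reagents that add atoms: N,O-dimethylhydroxylamine hydrochloride, CNOC.Cl
Why: Standard Schotten–Baumann-type N-acylation giving a Weinreb amide, which later stops cleanly at the ketone stage.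

**Step 2**
Reactants: 4 2,2,6-trimethyl-4H-1,3-dioxin-4-one (2 equiv); 5 acetyl chloride (1 equiv)
Product: 6 2,2-dimethyl-6-(2-oxopropyl)-4H-1,3-dioxin-4-one
Conditions: LiHMDS (2 equiv), THF, −78 °C; then AcCl, −78 → −40 °C; aq. NH4Cl
Reagents that add atoms: acetyl chloride, CC(=O)Cl
Why: Vinylogous (γ) C-acylation of the lithium dienolate of the dioxinone; the second equivalent of enolate absorbs the acidic β-keto product.

**Step 3**
Reactants: 6 keto-dioxinone; 3 N-methoxy-N-methylhexanamide
Product: 7 6-(2,4-dioxononyl)-2,2-dimethyl-4H-1,3-dioxin-4-one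
Conditions: LDA (2.5 equiv), THF, −78 °C; then 3, −78 → −20 °C; cold 1 M HCl quench; use promptly
Reagents that add atoms: N-methoxy-N-methylhexanamide, CCCCCC(=O)N(C)OC (delivers the hexanoyl group)
Why: Crossed Claisen condensation of the 1,3-dicarbonyl-type dianion, which reacts at its last-formed terminal CH2⁻ (Hauser/Weiler regiochemistry), with the Weinreb chelate preventing over-addition.

**Step 4**
Reactants: 7 diketo-dioxinone; 8 benzyl alcohol (1.2 equiv)
Product: 9 benzyl 2,4-dihydroxy-6-pentylbenzoate (benzyl olivetolate)
Conditions: PhMe, 110 °C, 1 h; then K2CO3, i-PrOH/CH2Cl2, rt; then HCl (dioxane), rt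
Reagents that add atoms: benzyl alcohol, OCc1ccccc1
Why: Retro-hetero-Diels–Alder loss of acetone gives an acylketene that BnOH traps as the 3,5,7-trioxododecanoate; base-mediated C2→C7 aldol cyclisation and acid dehydration then give the resorcylate (biomimetic polyketide aromatisation).

**Step 5 (key step)**
Reactants: 7 diketo-dioxinone (1.0 equiv); 9 benzyl olivetolate (1.2 equiv, excess recovered)
Product: 10 benzyl 4-[(2,4-dihydroxy-6-pentylbenzoyl)oxy]-2-hydroxy-6-pentylbenzoate
Conditions: PhMe, 110 °C, N2 sweep to remove acetone; cool; Et3N (2 equiv), CH2Cl2, 4 Å MS, rt; then TFA, CH2Cl2, 0 °C → rt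
Reagents that add atoms: none beyond reactants 7 and 9
Why: Proposed new method: the thermally generated acylketene should be captured by the only non-chelated, unhindered phenol of 9 (the 4-OH; the 2-OH is hydrogen-bonded to the benzoate C=O) to give an aryl 3,5,7-trioxododecanoate, which a non-nucleophilic amine base cyclises (C2→C7 aldol) and TFA dehydrates, so the depside ester and the A ring form in one operation; the closest known chemistry is dioxinone thermolysis/alcohol trapping/aromatisation to resorcylate alkyl esters and phenol trapping of acylketenes to aryl acetoacetates, and alkoxide/alcohol media are avoided so the aryl ester is not cleaved or lost by pyrone formation.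

**Step 6**
Reactants: 10 depside triol; 11 iodomethane (1.1 equiv)
Product: 12 benzyl 2-hydroxy-4-[(2-hydroxy-4-methoxy-6-pentylbenzoyl)oxy]-6-pentylbenzoate
Conditions: K2CO3 (1.1 equiv), acetone, rt
Reagents that add atoms: iodomethane, CI
Why: Williamson O-methylation selective for the A-ring 4-OH, the only phenol not chelated to an ortho ester carbonyl and the most acidic (para to the ester); this is the established selectivity for 2,4-dihydroxybenzoates.

**Step 7**
Reactants: 12 depside benzyl ester
Product: 13 perlatolic acid
Conditions: H2 (1 atm), 10% Pd/C, EtOAc, rt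
Reagents that add atoms: none
Why: Neutral hydrogenolysis of the benzyl ester leaves the depside aryl ester, aryl methyl ether and phenols intact, and room temperature avoids decarboxylation of the salicylic-type acid.

## Compound list

1 | hexanoyl chloride | CCCCCC(=O)Cl | starting material
2 | N,O-dimethylhydroxylamine hydrochloride | CNOC.Cl | starting material
3 | N-methoxy-N-methylhexanamide | CCCCCC(=O)N(C)OC | intermediate
4 | 2,2,6-trimethyl-4H-1,3-dioxin-4-one | CC1=CC(=O)OC(C)(C)O1 | starting material
5 | acetyl chloride | CC(=O)Cl | starting material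
6 | 2,2-dimethyl-6-(2-oxopropyl)-4H-1,3-dioxin-4-one | CC(=O)CC1=CC(=O)OC(C)(C)O1 | intermediate
7 | 6-(2,4-dioxononyl)-2,2-dimethyl-4H-1,3-dioxin-4-one | CCCCCC(=O)CC(=O)CC1=CC(=O)OC(C)(C)O1 | intermediate
8 | benzyl alcohol | OCc1ccccc1 | starting material
9 | benzyl 2,4-dihydroxy-6-pentylbenzoate | CCCCCc1cc(O)cc(O)c1C(=O)OCc1ccccc1 | intermediate
10 | benzyl 4-[(2,4-dihydroxy-6-pentylbenzoyl)oxy]-2-hydroxy-6-pentylbenzoate | CCCCCc1cc(OC(=O)c2c(O)cc(O)cc2CCCCC)cc(O)c1C(=O)OCc1ccccc1 | intermediate
11 | iodomethane | CI | starting material
12 | benzyl 2-hydroxy-4-[(2-hydroxy-4-methoxy-6-pentylbenzoyl)oxy]-6-pentylbenzoate | CCCCCc1cc(OC(=O)c2c(O)cc(OC)cc2CCCCC)cc(O)c1C(=O)OCc1ccccc1 | intermediate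
13 | perlatolic acid | CCCCCc1cc(OC(=O)c2c(O)cc(OC)cc2CCCCC)cc(O)c1C(=O)O | target

## Summary

**Total steps:** 7
**Longest linear sequence:** 6 (steps 2 → 3 → 4 → 5 → 6 → 7 from dioxinone 4); step 1 is a one-step side branch.

**Three steps most likely to fail, with fallbacks:**

1. **Step 5** – the phenol may trap the ketene poorly, or the aryl triketo-ester may collapse to a 4-hydroxy-2-pyrone with loss of ArOH instead of aromatising.
   Fallback: aromatise 7 with the acetonide retained (Et3N, CH2Cl2) to 7-hydroxy-2,2-dimethyl-5-pentyl-4H-1,3-benzodioxin-4-one, O-methylate it, then photolyse (about 300 nm) with 9 so the o-quinone ketene is trapped by the 4-OH. This gives 12 directly and removes step 6.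

2. **Step 3** – the dianion Claisen may give low yield or the wrong regiochemistry, and 7 is labile.
   Fallback: soft-enolate route. C-acylate allyl 4-(2,2-dimethyl-4-oxo-4H-1,3-dioxin-6-yl)-3-oxobutanoate with hexanoyl chloride (MgCl2, pyridine), then Pd(PPh3)4/morpholine deallylation–decarboxylation to 7.

3. **Step 6** – over-methylation or base-induced depside trans-acylation.
   Fallback: install the methyl ether before the depside bond. Make 2-hydroxy-4-methoxy-6-pentylbenzoic acid from the methylated benzodioxinone above (saponification) and esterify it with 9 using TFAA, then hydrogenolyse as in step 7.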